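**Plan**

1. Retrosynthesis: the two MOM ethers come off last. Ring C is opened at C2–C3 by a retro-[1,3] shift to the isomeric cyclic enol acetal, a 2-aryl-4-methylidene-4H-1,3-benzodioxine. Its exocyclic carbon is cut back to the lactone carbonyl of a 1,3-benzodioxin-4-one, and the two acetal C–O bonds are cut to a ring A salicylic acid and a ring B aldehyde.
2. The C8 prenyl group is traced to an aromatic Claisen rearrangement of a 1,1-dimethylallyl ether on the salicylate oxygen, so that prenyl and the future O1 sit on neighbouring carbons by construction. The ring B prenyl group comes from a Stille coupling.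
3. Forward order: ring B aldehyde; ring A acid; union of the two in a temporary 1,3-dioxin-4-one ring; carbonyl methylenation; [1,3] O-to-C rearrangement that closes ring C; deprotection.
4. Enabling feature: ring C is a β-aryloxy ketone (O1–C2–C3–C4=O), so C4–O and O1 can be stored as the enol ether and acetal oxygens of an easily made six-membered acetal. The 4-methoxy group of ring B, para to C2, stabilises the oxocarbenium ion O1=C2, and the C5 oxygen of ring A, peri to C4, chelates the metal enolate.
5. Stereochemistry: C2 is the only stereocenter. The acetal is carried racemic, its configuration is erased at the oxocarbenium ion, and (2S) is set in the C2–C3 bond formation by a chiral scandium Lewis acid, so both acetal enantiomers converge on one product.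

Key step: step 9

Remark: prenyl = 3-methylbut-2-en-1-yl; MOM = methoxymethyl; Ph-pybox = 2,6-bis(4-phenyl-4,5-dihydro-1,3-oxazol-2-yl)pyridine; ring positions are numbered as in the flavanone (O1, C2, C3, C4, C4a, C5–C8, C8a) and, for the benzodioxine precursors, O1, C2, O3, C4.

**Step 1**
Reactants: 1 3-bromo-4-methoxybenzaldehyde; 2 tributyl(3-methylbut-2-en-1-yl)stannane
Product: 3 4-methoxy-3-(3-methylbut-2-en-1-yl)benzaldehyde
Conditions: Pd(PPh3)4 (5 mol %), DMF, 100 °C
Reagents that add atoms: none
Why: Stille coupling, in which oxidative addition of zerovalent palladium to the aryl bromide, transfer of the allylic group from tin and reductive elimination at the unsubstituted allyl terminus should give the linear prenyl arene while the aldehyde is untouched by the neutral conditions.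

**Step 2**
Reactants: 4 methyl 2,4,6-trihydroxybenzoate
Product: 5 methyl 2-hydroxy-4,6-bis(methoxymethoxy)benzoate
Conditions: MOMCl (2.2 equiv), iPr2NEt, CH2Cl2, 0 °C to rt
Reagents that add atoms: chloromethyl methyl ether (MOMCl), COCCl
Why: Williamson-type etherification in which the para hydroxyl and one of the two equivalent ortho hydroxyls react, while the last ortho hydroxyl is held back by its hydrogen bond to the ester carbonyl, as is usual for 2,4,6-trihydroxyaryl carbonyl compounds.

**Step 3**
Reactants: 5 methyl 2-hydroxy-4,6-bis(methoxymethoxy)benzoate; 6 3-chloro-3-methylbut-1-yne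
Product: 7 methyl 2,4-bis(methoxymethoxy)-6-[(2-methylbut-3-yn-2-yl)oxy]benzoate
Conditions: DBU, CuCl2·2H2O (cat.), MeCN, 0 °C
Reagents that add atoms: none
Why: Copper-catalysed propargylic etherification of the phenoxide with the tertiary propargylic chloride is the standard way to place a 1,1-dimethylpropargyl group on a hydrogen-bonded phenol, and the only free hydroxyl of 5 is the one that will become the ring oxygen O1.

**Step 4**
Reactants: 7 methyl 2,4-bis(methoxymethoxy)-6-[(2-methylbut-3-yn-2-yl)oxy]benzoate
Product: 8 methyl 2,4-bis(methoxymethoxy)-6-[(2-methylbut-3-en-2-yl)oxy]benzoate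
Conditions: H2 (1 atm), Pd/CaCO3 poisoned with Pb(OAc)2, quinoline, EtOAc, rt
Reagents that add atoms: none
Why: Lindlar semihydrogenation should stop at the terminal alkene and so give the 1,1-dimethylallyl ether needed for the sigmatropic shift, with nothing else in 7 reducible under these conditions.

**Step 5**
Reactants: 8 methyl 2,4-bis(methoxymethoxy)-6-[(2-methylbut-3-en-2-yl)oxy]benzoate
Product: 10 methyl 2-hydroxy-4,6-bis(methoxymethoxy)-3-(3-methylbut-2-en-1-yl)benzoate, via ortho-prenyl cyclohexadienone 9 (not isolated)
Conditions: PhNEt2, 130 °C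
Reagents that add atoms: none
Why: Aromatic Claisen rearrangement, in which the [3,3] shift carries the allyl terminus to the only ortho carbon that bears hydrogen, turns the 1,1-dimethylallyl unit into the linear prenyl group and, after tautomerisation of dienone 9, frees the phenol next to it, so the hydroxyl that becomes O1 is by construction the neighbour of the prenyl group.

**Step 6**
Reactants: 10 methyl 2-hydroxy-4,6-bis(methoxymethoxy)-3-(3-methylbut-2-en-1-yl)benzoate
Product: 11 2-hydroxy-4,6-bis(methoxymethoxy)-3-(3-methylbut-2-en-1-yl)benzoic acid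
Conditions: KOH, EtOH/H2O, 75 °C; then cold 1 M HCl to pH 4
Reagents that add atoms: potassium hydroxide, [K+].[OH-]
Why: Saponification of the hindered salicylate needs heat, but MOM ethers and the prenyl group are stable to hydroxide, and cold acidification only to pH 4 should avoid MOM loss and decarboxylation of the electron-rich acid.

**Step 7**
Reactants: 11 2-hydroxy-4,6-bis(methoxymethoxy)-3-(3-methylbut-2-en-1-yl)benzoic acid; 3 4-methoxy-3-(3-methylbut-2-en-1-yl)benzaldehyde
Product: 13 2-[4-methoxy-3-(3-methylbut-2-en-1-yl)phenyl]-5,7-bis(methoxymethoxy)-8-(3-methylbut-2-en-1-yl)-4H-1,3-benzodioxin-4-one (racemic at C2), via bis(trimethylsilyl) derivative 12 (not isolated)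
Conditions: (Me3Si)2NH, THF, 25 °C, then evaporation; 3, Me3SiOTf (0.2 equiv), CH2Cl2, −78 °C; pyridine quench
Reagents that add atoms: none
Why: Silyl-transfer acetalisation of a bis-silylated hydroxy acid with an aldehyde under Me3SiOTf catalysis, the standard union for 1,3-dioxan-4-ones, should close the temporary dioxinone ring under aprotic conditions at low temperature, driven by formation of hexamethyldisiloxane; the acetal carbon forms racemic and needs no control.

**Step 8**
Reactants: 13 2-[4-methoxy-3-(3-methylbut-2-en-1-yl)phenyl]-5,7-bis(methoxymethoxy)-8-(3-methylbut-2-en-1-yl)-4H-1,3-benzodioxin-4-one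
Product: 14 2-[4-methoxy-3-(3-methylbut-2-en-1-yl)phenyl]-5,7-bis(methoxymethoxy)-4-methylidene-8-(3-methylbut-2-en-1-yl)-4H-1,3-benzodioxine (racemic at C2)
Conditions: Cp2TiMe2 (2.5 equiv), toluene, 70 °C, dark; filtration through basic alumina
Reagents that add atoms: dimethyltitanocene (Cp2TiMe2), [CH3-].[CH3-].[Ti+4].c1cc[cH-]c1.c1cc[cH-]c1
Why: Petasis methylenation, in which Cp2Ti=CH2 formed by thermal loss of methane adds [2+2] to the lactone carbonyl and cycloreverts, is established for the acylal carbonyl of 1,3-dioxan-4-ones, and its non-acidic conditions spare the MOM ethers, the acetal and the trisubstituted alkenes.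

**Step 9**
Reactants: 14 2-[4-methoxy-3-(3-methylbut-2-en-1-yl)phenyl]-5,7-bis(methoxymethoxy)-4-methylidene-8-(3-methylbut-2-en-1-yl)-4H-1,3-benzodioxine
Product: 16 (2S)-2-[4-methoxy-3-(3-methylbut-2-en-1-yl)phenyl]-5,7-bis(methoxymethoxy)-8-(3-methylbut-2-en-1-yl)-2,3-dihydro-4H-chromen-4-one, via scandium-bound ring-opened oxocarbenium enolate 15 (not isolated)
Conditions: Sc(OTf)3 (10 mol %), Ph-pybox (12 mol %, single enantiomer chosen for the 2S configuration), 4 Å molecular sieves, CH2Cl2, −78 to −40 °C; Et3N quench
Reagents that add atoms: none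
Why: Proposed new method: the chiral trivalent scandium Lewis acid binds the enol ether oxygen O3 of 14 and the C2–O3 bond ionises, helped by the lone pair of O1 and the para-methoxy group of ring B, to give a planar aryloxy-oxocarbenium ion tethered to a scandium enolate (15), so that both enantiomers of the racemic acetal converge on one achiral cation. Rotation about C4–C4a then brings the enolate oxygen beside the C5 methoxymethoxy oxygen, which chelates scandium in a six-membered ring and turns the enolate carbon towards C2; the C2–C3 bond forms by a 6-(enolendo)-endo-trig closure that makes ring C and releases the C4 ketone. The closest known reaction types are the Petasis–Ferrier rearrangement of 4-methylidene-1,3-dioxanes to tetrahydropyran-4-ones under Me2AlCl and the chiral Lewis acid-catalysed Claisen and [1,3] O-to-C rearrangements of chelating vinyl ethers that pass through a ligand-bound enolate; neither has been shown on a benzo-fused enol acetal with catalyst control of a lone stereocenter. C2 is the only new stereocenter and is set by the catalyst: one phenyl group of the C2-symmetric ligand shields one face of the chelated enolate at C3, the tethered oxocarbenium ion can reach the open face only with its aryl group pseudo-equatorial, and this is planned to give (2S) with one enantiomer of the ligand, the sense of induction to be established on the first run. The step needs C-attack rather than O-attack of the enolate (O-attack only returns 14), enolate capture ahead of a Prins attack by the C8 prenyl alkene or loss of a MOM group, and no racemic background reaction; the tethered ion pair, the much higher nucleophilicity of the enolate, the low temperature and the exclusion of protic acid by the sieves should secure these.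

**Step 10**
Reactants: 16 (2S)-2-[4-methoxy-3-(3-methylbut-2-en-1-yl)phenyl]-5,7-bis(methoxymethoxy)-8-(3-methylbut-2-en-1-yl)-2,3-dihydro-4H-chromen-4-one
Product: 17 (2S)-5,7-dihydroxy-2-[4-methoxy-3-(3-methylbut-2-en-1-yl)phenyl]-8-(3-methylbut-2-en-1-yl)-2,3-dihydro-4H-chromen-4-one
Conditions: 3 M aq. HCl (few equiv), MeOH, 40 °C, short reaction time
Reagents that add atoms: none
Why: Acid-catalysed methanolysis of aryl MOM ethers is the usual last step for prenylated flavanones; C2 should not epimerise under mild acid, and the short reaction time limits cyclisation of the C8 prenyl group onto the 7-hydroxyl.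

**Compound list**

1 | 3-bromo-4-methoxybenzaldehyde | COc1ccc(C=O)cc1Br | starting material
2 | tributyl(3-methylbut-2-en-1-yl)stannane | CCCC[Sn](CCCC)(CCCC)CC=C(C)C | starting material
3 | 4-methoxy-3-(3-methylbut-2-en-1-yl)benzaldehyde | COc1ccc(C=O)cc1CC=C(C)C | intermediate
4 | methyl 2,4,6-trihydroxybenzoate | COC(=O)c1c(O)cc(O)cc1O | starting material
5 | methyl 2-hydroxy-4,6-bis(methoxymethoxy)benzoate | COC(=O)c1c(O)cc(OCOC)cc1OCOC | intermediate
6 | 3-chloro-3-methylbut-1-yne | CC(C)(Cl)C#C | starting material
7 | methyl 2,4-bis(methoxymethoxy)-6-[(2-methylbut-3-yn-2-yl)oxy]benzoate | COC(=O)c1c(OC(C)(C)C#C)cc(OCOC)cc1OCOC | intermediate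
8 | methyl 2,4-bis(methoxymethoxy)-6-[(2-methylbut-3-en-2-yl)oxy]benzoate | COC(=O)c1c(OC(C)(C)C=C)cc(OCOC)cc1OCOC | intermediate
9 | methyl 2,4-bis(methoxymethoxy)-5-(3-methylbut-2-en-1-yl)-6-oxocyclohexa-1,3-diene-1-carboxylate (racemic) | COC(=O)C1=C(OCOC)C=C(OCOC)C(CC=C(C)C)C1=O | intermediate (not isolated)
10 | methyl 2-hydroxy-4,6-bis(methoxymethoxy)-3-(3-methylbut-2-en-1-yl)benzoate | COC(=O)c1c(O)c(CC=C(C)C)c(OCOC)cc1OCOC | intermediate
11 | 2-hydroxy-4,6-bis(methoxymethoxy)-3-(3-methylbut-2-en-1-yl)benzoic acid | OC(=O)c1c(O)c(CC=C(C)C)c(OCOC)cc1OCOC | intermediate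
12 | trimethylsilyl 4,6-bis(methoxymethoxy)-3-(3-methylbut-2-en-1-yl)-2-[(trimethylsilyl)oxy]benzoate | C[Si](C)(C)OC(=O)c1c(O[Si](C)(C)C)c(CC=C(C)C)c(OCOC)cc1OCOC | intermediate (not isolated)
13 | 2-[4-methoxy-3-(3-methylbut-2-en-1-yl)phenyl]-5,7-bis(methoxymethoxy)-8-(3-methylbut-2-en-1-yl)-4H-1,3-benzodioxin-4-one (racemic) | O=C1OC(c2ccc(OC)c(CC=C(C)C)c2)Oc2c(CC=C(C)C)c(OCOC)cc(OCOC)c21 | intermediate
14 | 2-[4-methoxy-3-(3-methylbut-2-en-1-yl)phenyl]-5,7-bis(methoxymethoxy)-4-methylidene-8-(3-methylbut-2-en-1-yl)-4H-1,3-benzodioxine (racemic) | C=C1OC(c2ccc(OC)c(CC=C(C)C)c2)Oc2c(CC=C(C)C)c(OCOC)cc(OCOC)c21 | intermediate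
15 | ring-opened oxocarbenium enolate (drawn as the zwitterion without the scandium–ligand fragment on the enolate oxygen) | C=C([O-])c1c(OCOC)cc(OCOC)c(CC=C(C)C)c1[O+]=Cc1ccc(OC)c(CC=C(C)C)c1 | intermediate (not isolated)
16 | (2S)-2-[4-methoxy-3-(3-methylbut-2-en-1-yl)phenyl]-5,7-bis(methoxymethoxy)-8-(3-methylbut-2-en-1-yl)-2,3-dihydro-4H-chromen-4-one | COc1ccc([C@@H]2CC(=O)c3c(OCOC)cc(OCOC)c(CC=C(C)C)c3O2)cc1CC=C(C)C | intermediate
17 | (2S)-5,7-dihydroxy-2-[4-methoxy-3-(3-methylbut-2-en-1-yl)phenyl]-8-(3-methylbut-2-en-1-yl)-2,3-dihydro-4H-chromen-4-one | COc1ccc([C@@H]2CC(=O)c3c(O)cc(O)c(CC=C(C)C)c3O2)cc1CC=C(C)C | target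

**Step count**

Total steps: 10. Longest linear sequence: 9 (steps 2 to 10, from 4); step 1 is a one-step branch that joins at step 7.

**Steps most likely to fail**

Step 9 (proposed new method). The recombination of the enolate with the oxocarbenium ion may show poor facial selectivity. A racemic background ionisation by adventitious acid may compete. The oxocarbenium ion may be captured by the C8 prenyl alkene in a Prins cyclisation. The enantiomeric purity may erode through reversible ionisation of the benzylic C2–O1 bond of the product on the Lewis acid. The fallback uses known chemistry and sets out from 14. Mild hydrolysis (PPTS, wet THF, rt) should give 1-[2-hydroxy-4,6-bis(methoxymethoxy)-3-(3-methylbut-2-en-1-yl)phenyl]ethan-1-one F1 and return aldehyde 3. Claisen–Schmidt condensation of F1 with 3 (KOH, EtOH, rt) should give (E)-1-[2-hydroxy-4,6-bis(methoxymethoxy)-3-(3-methylbut-2-en-1-yl)phenyl]-3-[4-methoxy-3-(3-methylbut-2-en-1-yl)phenyl]prop-2-en-1-one F2. Its single free phenol allows only the 8-prenyl mode of oxa-Michael closure (NaOAc, EtOH, reflux) to racemic 2-[4-methoxy-3-(3-methylbut-2-en-1-yl)phenyl]-5,7-bis(methoxymethoxy)-8-(3-methylbut-2-en-1-yl)chroman-4-one F3. Preparative HPLC on a chiral stationary phase (cellulose tris(3,5-dimethylphenylcarbamate)) then separates the (2S) enantiomer, and the route is rejoined at 16.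

Step 7. The Lewis acid may remove or shift MOM groups, the intermediate oxocarbenium ion may be trapped by the neighbouring prenyl alkene, or the condensation may stall at the flanked silyl ether. The fallback sets out from 3 and replaces the silyl-transfer condensation by a Brønsted acid acetal exchange of a preformed acetal. HC(OMe)3 and catalytic PPTS in MeOH should give 4-(dimethoxymethyl)-1-methoxy-2-(3-methylbut-2-en-1-yl)benzene F4. F4 is then heated with acid 11 and catalytic PPTS in toluene at 60 °C over 5 Å molecular sieves, which take up the methanol, and the route is rejoined at 13.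

Step 5. The tertiary allyl ether may fragment to the phenol and isoprene, or the allyl group may go to the ester-bearing carbon and on to the para position by a Cope shift instead of the ortho [3,3] shift. The fallback sets out from 4 and installs the prenyl group by direct C-alkylation before protection. Prenyl bromide with DBU in THF at 0 °C should alkylate one of the two equivalent ring carbons to give methyl 2,4,6-trihydroxy-3-(3-methylbut-2-en-1-yl)benzoate F5. MOMCl (2.1 equiv) with iPr2NEt in CH2Cl2 should then protect the para hydroxyl and the less hindered ortho hydroxyl and leave the hydrogen-bonded hydroxyl flanked by the prenyl group, and the route is rejoined at 10. The position of the free hydroxyl would have to be confirmed, which is why this is the fallback and not the route.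

**Further compounds**

F1 | step 9 | 1-[2-hydroxy-4,6-bis(methoxymethoxy)-3-(3-methylbut-2-en-1-yl)phenyl]ethan-1-one | CC(=O)c1c(O)c(CC=C(C)C)c(OCOC)cc1OCOC
F2 | step 9 | (E)-1-[2-hydroxy-4,6-bis(methoxymethoxy)-3-(3-methylbut-2-en-1-yl)phenyl]-3-[4-methoxy-3-(3-methylbut-2-en-1-yl)phenyl]prop-2-en-1-one | COCOc1cc(OCOC)c(CC=C(C)C)c(O)c1C(=O)/C=C/c1ccc(OC)c(CC=C(C)C)c1
F3 | step 9 | racemic 2-[4-methoxy-3-(3-methylbut-2-en-1-yl)phenyl]-5,7-bis(methoxymethoxy)-8-(3-methylbut-2-en-1-yl)chroman-4-one | COc1ccc(C2CC(=O)c3c(OCOC)cc(OCOC)c(CC=C(C)C)c3O2)cc1CC=C(C)C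
F4 | step 7 | 4-(dimethoxymethyl)-1-methoxy-2-(3-methylbut-2-en-1-yl)benzene | COc1ccc(C(OC)OC)cc1CC=C(C)C
F5 | step 5 | methyl 2,4,6-trihydroxy-3-(3-methylbut-2-en-1-yl)benzoate | COC(=O)c1c(O)cc(O)c(CC=C(C)C)c1O
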